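1. Friday's run leaves 19% of the charged Q as D at the end and Saturday's leaves 15%, with J read at 0% and 0%. G in this flask lies between those two runs, so I take 17.0% for D.

common to all: Q 0.11 M
- Friday's: L 0.11 M; G 0.028 M; run made earlier
- Saturday's: L 0.11 M; G 0.11 M; run made earlier
- flask: L 0.110 M; G 0.0550 M; time 20 min

| run | time / min | J / % | D / % |
|---|---|---|---|
| Friday's | 0.250 | 29 | 8 |
| Friday's | 1.00 | 29 | 19 |
| Friday's | 5.00 | 3 | 17 |
| Friday's | 25.0 | 0 | 19 |
| Saturday's | 0.250 | 28 | 11 |
| Saturday's | 1.00 | 27 | 18 |
| Saturday's | 5.00 | 0 | 14 |
| Saturday's | 25.0 | 0 | 15 |

(readings scatter by 1.5 percentage points)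
- the moment within 20 min at which there is most J
- the amount of J, in percent of the Q charged, at that time
- earliest time at which at least nineteen twentieths of that best amount are there, in min
- latest time at which they still are, in min
- reactions considered so far: L + J -> X; Q -> D; Q + G -> Z; Q -> J

2. I carry one quantity, T, the share of charged Q that ever passes through J; chemists would call it a selectivity. What became D never reaches J, so I put my ceiling on T in this flask at 83.0%. Friday's first readings give J/D = 3.62. That ratio leaves out any J already gone on to X, so I take it times my D as my floor on T, 61.6%. I commit to the middle, 72.3%.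

3. Friday's J reads 29% at 0.250 min and 29% at 1.00 min, so I look for the peak between those times. Friday's first D reading gives Q in that run a half-life of about 0.317 min, and I use it for this flask.

4. After two half-lives, 0.634 min, I reckon 75.0% of Q spent, so J and X together hold about 54.2%. I take that as my ceiling on the peak of J in this flask. My floor is Saturday's reading of 28% at 0.250 min, taken with more G.

5. By 1.00 min, Friday's D reads about its end value, so I treat Q as spent there and X as holding about T minus Friday's J, 43.3%. Letting X grow evenly from the first reading, where I count it as nothing, gives 22.2% at my time, and that leaves J at about 32.1%.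

6. The forecast, reached by "Stepping this by hand", gives 36% at 0.5 min, open from 0.36 min to 0.7 min. That is inside my bracket and above my figure.

7. The flask gives 33.8% at 0.529 min, open from 0.364 min to 0.751 min, inside the bracket too.

    L + J → X (k = 0.280 L mol⁻¹ s⁻¹)
    Q → D (k = 0.00750 s⁻¹)
    Q + G → Z (k = 0.0700 L mol⁻¹ s⁻¹)
    Q → J (k = 0.0320 s⁻¹)

T is the height J shares with X. With L + J → X taken away, the flask's highest J is 74.4% instead of 33.8%.

Take a neighbour flask, like this one but with less L: c_L is 0.044 M, or 0.400 equiv, so I expect L to be the limiting reagent, and T minus that leaves 32.3% as J. Computed, that neighbour flask ends with J at 34.4% and L at 0%.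

The readings are simulated for substances that don't exist; the scatter is artificial.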